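## Analysis of the target

The target (42) is a tetracyclic ether. In the numbering used here, a ten-membered carbocycle C1–C10 is bridged by an oxygen between C2 and C9. This gives a tetrahydrofuran (O, C2, C1, C10, C9) and a nine-membered oxonane (O, C2–C9). A cyclohexenone (C1, C10, C11(Me)=C12, C13(=O), C14) is fused at C1–C10, and an oxepane (C3, O, C16, C15(Me), C14, C1, C2) ties C14 back to C3. There are ten stereocentres (C1, C2, C3, C4, C6, C7, C9, C10, C14, C15). H1, H10 and H14 are cis on the cyclohexenone. On the tetrahydrofuran, C3 and C8 are cis to each other and trans to the ring-B bonds. The C15 methyl is trans to C13, and the C6 acetate and C7 tertiary alcohol are threo. Sensitive groups are the enone with its epimerisable C14–H, the two secondary acetates next to a free tertiary alcohol, and the β-alkoxy carbonyl relationships that appear on the way. The hard points are the fully substituted ether carbon C3 (methyl, C2, C4, oxygen), the nine-membered ring, and the C15 methyl, which is the less stable epimer once a six-membered ring A is locked. The strategy rests on the oxepane bond C3–O. Because that oxygen sits on the fully substituted C3 and its other neighbour is C16, C3 can first be an all-carbon quaternary centre alpha to a C16 ketone in a carbocycle C16–C15–C14–C1–C2–C3, and the oxygen can be inserted afterwards.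

## Retrosynthetic reasoning

**Acetates and enone (42 ⇒ 41 ⇒ 40).** The two secondary acetates go on last, since the tertiary C7 alcohol does not acylate. The enone 41 is unveiled from the allylic C13 carbinol of tetraol 40, because hydride steps late in the route cannot spare a ketone.

**C7 carbinol (40 ⇒ 39 ⇒ 38).** The C7 methyl and hydroxyl are traced to an exocyclic alkene. Hydroxyl-directed epoxidation of 38 followed by hydride opening at the CH2 end sets C7 from C6, so no separate methyl addition to a ketone is needed.

**Nine-membered ring (38 ⇒ 37).** The ring is cut at C6–C7, between an alkenyl iodide on the C9 arm and an aldehyde on the C3 arm. This bond forms a secondary alcohol that is needed anyway and leaves the C7 alkene for the previous operation. Cutting C4–C5 or C5–C6 would need an enolate in a medium-ring closure.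

**C4–C5 (37 ⇒ 35 ⇒ 34 ⇒ 33).** C5 and C6 come from an allyl group added to the C4 aldehyde of 33. The oxepane oxygen on C3 allows a chelate, so C4 is set by the existing C3 centre.

**The C9 arm and the ether (33 ⇒ 31 ⇒ 27 ⇒ 24).** The alkenyl iodide of 31 comes from a one-carbon homologated alkyne, which in turn comes from the primary alcohol on C7. The cyclic ether of 27 comes from lactone 24 through its lactol, which keeps the C3–O bond intact.

**Key disconnection (24 ⇒ 23).** The C3–O bond is cut back to the C3–C16 bond of cyclohexanone 23. The forward reaction must insert oxygen on the C3 side of the C16 carbonyl with retention and must leave the enone alone.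

**C13 oxygen and C15 methyl (23 ⇒ 22 ⇒ 21).** The enone oxygen is put in by allylic oxidation of the C11=C12 alkene, and the methyl by alkylation of the only possible enolate of the C16 ketone. Both come late so that no second enolisable carbonyl is present when the methyl is introduced.

**Tetrahydrofuran (18 ⇒ 16 ⇒ 14).** The O–C9 bond is cut. A conjugate addition of the C2 hydroxyl to an enoate made from lactol 16 closes the ring reversibly, so C9 is set under thermodynamic control.

**Ring B (14 ⇒ 13 ⇒ 8 + 12).** C1–C10 and C13–C14 are cut in a [4+2] sense. The enone of 8 has C1 alpha and C14 beta to the C2 carbonyl. The 2-phosphoryloxy group of diene 12 makes C13 the nucleophilic terminus, and one dissolving-metal step then removes it and sets C2.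

**Ring A and C3 (8 ⇒ 5 ⇒ 4 ⇒ 3 ⇒ 1 + 2; 12 ⇒ 11 ⇒ 9 + 10).** C3 lies between the two carbonyls of dione 1, so it is made by hydroxymethylation and fixed by a desymmetrising reduction. The carbinol formed there is the future C16 (re-oxidised later). The surviving ketone is C2, whose alpha and beta positions are exactly where ring B must be fused.

## Alternatives that were turned down

**Alternative 1: cycloaddition onto an unsaturated lactone.**
- Disconnection and key step: ring B is cut at C1–C14 and C10–C11. A 2-silyloxy diene spanning C11–C14 adds endo to the C1=C10 bond of an unsaturated γ-lactone that already holds C2, the ring oxygen and C9, giving the cis-fused lactone A1.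
- For it: it is convergent, one step sets C1, C10 and C14, and the C13 oxygen arrives in place as a silyl enol ether. On that last point it is stronger than the chosen route, which needs an allylic oxidation.
- Against it: C3 must be built beforehand as an acyclic tertiary ether centre next to C2. The diene is substituted at both termini, one with the branched C15 arm, and the dienophile is a β-substituted lactone, so the cycloaddition should be slow and its sense at C14 uncertain. The oxepane must still be closed by alkylating the tertiary C3 oxygen with C16, a seven-membered closure at a hindered alkoxide. C11 is set only to be removed.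
- Comparison: the chosen route is longer and linear, but it makes the C3–O bond without ever alkylating a tertiary oxygen.

**Alternative 2: epoxide-opening and etherification cascade.**
- Disconnection and key step: both ether bonds O–C2 and O–C16 are cut, back to a ten-membered carbocycle with a 2,3-epoxide, a C9 hydroxyl and a C16 sulfonate. On deprotonation the C9 alkoxide opens the epoxide at C2 (5-exo, inversion), and the freed C3 alkoxide displaces the C16 leaving group, giving tetracycle A2.
- For it: two rings and two C–O bonds form in one flask, C2 and C3 follow stereospecifically from the epoxide, and A2 is only a few deprotections and acylations from the target. In late-stage economy it is clearly stronger than the chosen route.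
- Against it: the substrate of that step must already be the ten-membered carbocycle with C4, C6 and C7 oxygenated and with a trisubstituted alkene epoxidised on the correct face of a flexible ring. The hardest part of the problem is moved into a precursor with no obvious source of control. The second closure is again a tertiary alkoxide forming a seven-membered ring by displacement, in competition with elimination and with attack by the other oxygens.
- Comparison: the chosen route builds small rings first, where selectivity can be argued from chair models, and offers defined control at C3 in exchange for more steps.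

**Alternative 3: oxonium ylide rearrangement.**
- Disconnection and key step: O–C9 and C8–C9 are cut. A copper carbenoid made from a diazoketone with Cu(CF3COCHCOCF3)2 is captured by a tetrahydropyran oxygen, and the ylide undergoes a [2,3] shift onto an isopropenyl group, giving the bridged oxonene ketone A3.
- For it: the medium ring is made early by ring expansion instead of end-to-end cyclisation. This is stronger than the late chromium-mediated closure of the chosen route, which is one of its weakest steps.
- Against it: A3 contains only two of the four rings. Ring B with C1, C10 and C14, the C15 centre and the oxepane remain, and the oxepane would once more require alkylation of the tertiary C3 oxygen. The Z alkene at C6–C7 must later be oxidised on one face and differentiated, and [1,2] shift or C–H insertion can divert the ylide.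
- Comparison: the chosen route accepts the risk of a late macrocyclisation in return for a secure C3 and a secure oxepane.

Key step: step 18

Assumption: locants C1–C16 are those fixed in the analysis. The carbinol carbon C13 in 25–32 and 40, the lactol carbon C16 in 16, 25 and 26, and the new carbinol carbon in 36 are taken as epimer mixtures that converge later.

## Route

Step 1
Reactants: 1 2-methylcyclohexane-1,3-dione; 2 formaldehyde
Product: 3 2-(hydroxymethyl)-2-methylcyclohexane-1,3-dione
Conditions: 37% aq. CH2O, H2O, rt
Reagents that add atoms: none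
Why: Aldol hydroxymethylation of the enolised dione at its only nucleophilic carbon creates the quaternary carbon that becomes C3 and attaches C4; no base is added because the product loses formaldehyde by retro-aldol cleavage under basic conditions.

Step 2
Reactants: 3 2-(hydroxymethyl)-2-methylcyclohexane-1,3-dione
Product: 4 2-methyl-2-{[(triisopropylsilyl)oxy]methyl}cyclohexane-1,3-dione
Conditions: i-Pr3SiOSO2CF3, 2,6-lutidine, CH2Cl2, −78 to 0 °C
Reagents that add atoms: triisopropylsilyl trifluoromethanesulfonate, CC(C)[Si](OS(=O)(=O)C(F)(F)F)(C(C)C)C(C)C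
Why: Silylation with a hindered weak base avoids the retro-aldol; the triisopropylsilyl ether is chosen because it survives dissolving metal, hydrides and peracid and stays on while a primary tert-butyldimethylsilyl ether is removed in step 22.

Step 3
Reactants: 4 2-methyl-2-{[(triisopropylsilyl)oxy]methyl}cyclohexane-1,3-dione
Product: 5 (2S,3S)-3-hydroxy-2-methyl-2-{[(triisopropylsilyl)oxy]methyl}cyclohexan-1-one (hydroxyl cis to the silyloxymethyl group)
Conditions: (R)-1-methyl-3,3-diphenyltetrahydro-1H,3H-pyrrolo[1,2-c][1,3,2]oxazaborole (20 mol %), BH3·SMe2 (0.6 equiv), THF, −30 °C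
Reagents that add atoms: none
Why: CBS reduction desymmetrises the prochiral dione: the catalyst, treating the quaternary carbon as the large group, should give the (S)-carbinol, and hydride should arrive anti to the bulkier silyloxymethyl group; together these choose one carbonyl and so fix the quaternary carbon (future C3). The carbinol is the future C16 and the remaining ketone is C2.

Step 4
Reactants: 5 (2S,3S)-3-hydroxy-2-methyl-2-{[(triisopropylsilyl)oxy]methyl}cyclohexan-1-one
Product: 6 (2S,3S)-3-(benzyloxy)-2-methyl-2-{[(triisopropylsilyl)oxy]methyl}cyclohexan-1-one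
Conditions: Cl3CC(=NH)OCH2Ph, CF3SO3H (5 mol %), CH2Cl2/cyclohexane, 0 °C
Reagents that add atoms: benzyl 2,2,2-trichloroacetimidate, N=C(OCc1ccccc1)C(Cl)(Cl)Cl
Why: Acid-catalysed benzylation avoids an alkoxide beta to the ketone, which would open the ring by retro-aldol; benzyl is chosen because it is removed in step 9 without an extra operation.

Step 5
Reactants: 6 (2S,3S)-3-(benzyloxy)-2-methyl-2-{[(triisopropylsilyl)oxy]methyl}cyclohexan-1-one
Product: 8 (5S,6S)-5-(benzyloxy)-6-methyl-6-{[(triisopropylsilyl)oxy]methyl}cyclohex-2-en-1-one, via trimethylsilyl enol ether 7 (not isolated)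
Conditions: LiN(i-Pr)2, Me3SiCl, THF, −78 °C; then Pd(OAc)2 (10 mol %), O2, DMSO, rt
Reagents that add atoms: none
Why: Saegusa–Ito dehydrogenation; only C1 can be enolised because C3 is quaternary, so the C1=C14 enone forms without regiochemical choice.

Step 6
Reactants: 9 2-(benzyloxy)acetaldehyde; 10 3-(triphenylphosphoranylidene)butan-2-one
Product: 11 (E)-5-(benzyloxy)-3-methylpent-3-en-2-one
Conditions: toluene, 90 °C
Reagents that add atoms: none
Why: Wittig reaction of a stabilised acyl ylide should give the E trisubstituted enone, which places the C9 arm on the outside of the later diene.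

Step 7
Reactants: 11 (E)-5-(benzyloxy)-3-methylpent-3-en-2-one
Product: 12 diethyl (E)-5-(benzyloxy)-3-methylpenta-1,3-dien-2-yl phosphate
Conditions: LiN(i-Pr)2, THF, −78 °C; then (EtO)2P(O)Cl, HMPA, −78 to 0 °C
Reagents that add atoms: diethyl chlorophosphate, CCOP(=O)(Cl)OCC
Why: Kinetic deprotonation at the methyl group and O-phosphorylation give the cross-conjugated enol phosphate; the phosphate tolerates Lewis acid, directs the cycloaddition like any 2-oxy substituent and can be removed reductively.

Step 8
Reactants: 8 (5S,6S)-5-(benzyloxy)-6-methyl-6-{[(triisopropylsilyl)oxy]methyl}cyclohex-2-en-1-one; 12 diethyl (E)-5-(benzyloxy)-3-methylpenta-1,3-dien-2-yl phosphate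
Product: 13 cis-octalone (C2 ketone; C11=C12 enol diethyl phosphate; benzyl ethers on the C9 and C16 oxygens; H1, H10 and H14 cis; ring B on the face of ring A opposite to the C16 and C4 oxygens)
Conditions: Me2AlCl (0.5 equiv), CH2Cl2, −20 °C to rt
Reagents that add atoms: none
Why: Lewis-acid-promoted Diels–Alder reaction; C13, next to the oxygen-bearing C12, has the largest coefficient and bonds to the beta carbon C14 while the substituted terminus C10 bonds to C1 (para and ortho rules agree). Endo addition anti to the C16 benzyloxy and C3 silyloxymethyl groups should set C1, C10 and C14.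

Step 9
Reactants: 13 cis-octalone
Product: 14 triol (hydroxyls on C2, C9 and C16; C11=C12 alkene; C2 hydroxyl equatorial, cis to the silyloxymethyl group and trans to C10)
Conditions: Li, NH3 (l), THF, t-BuOH, −78 to −33 °C; then NH4Cl
Reagents that add atoms: none
Why: One dissolving-metal reduction does three jobs: the enol phosphate is cleaved to the C11=C12 alkene without migration, both benzyl ethers are removed, and the C2 ketone is reduced to the thermodynamically preferred equatorial alcohol (the axial epimer would be syn-axial to the C14–C13 bond), which sets C2.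

Step 10
Reactants: 14 triol
Product: 15 γ-lactone (C9 carbonyl bound to the C2 oxygen; trans-fused to ring A and cis-fused to ring B; C16 hydroxyl free)
Conditions: TEMPO (2,2,6,6-tetramethylpiperidin-1-oxyl, 10 mol %), PhI(OAc)2 (2.5 equiv), CH2Cl2, rt
Reagents that add atoms: none
Why: Oxoammonium oxidation is selective for the primary alcohol; the hydroxy aldehyde closes onto the C2 hydroxyl and the lactol is oxidised on to the lactone, while the hindered secondary C16 alcohol is left.

Step 11
Reactants: 15 γ-lactone
Product: 16 lactol (hemiacetal at C9)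
Conditions: i-Bu2AlH, CH2Cl2, −78 °C
Reagents that add atoms: none
Why: Partial reduction of a lactone to its lactol at low temperature, where the aluminium hemiacetal does not collapse.

Step 12
Reactants: 16 lactol
Product: 18 tetrahydrofuran ester (methyl ester of the acetic acid arm on C9; C16 hydroxyl free), via hydroxy enoate 17 (not isolated)
Conditions: Ph3P=CHCO2Me, toluene, 80 °C; then 1,8-diazabicyclo[5.4.0]undec-7-ene (0.2 equiv), rt
Reagents that add atoms: methyl (triphenylphosphoranylidene)acetate, COC(=O)C=P(c1ccccc1)(c1ccccc1)c1ccccc1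
Why: Wittig reaction on the open-chain aldehyde gives the E enoate, and the C2 alkoxide adds 5-exo in an oxa-Michael reaction to form O–C9; the addition is reversible, so C9 should settle with its arm trans to C11 on C10 and cis to C3 across the ring.

Step 13
Reactants: 18 tetrahydrofuran ester
Product: 19 diol (primary hydroxyl on C7; secondary hydroxyl on C16)
Conditions: LiAlH4, THF, 0 °C
Reagents that add atoms: none
Why: Ester reduction; the ester is removed now because it would compete as a second enolisable carbonyl in step 16 and would complicate the hydride reduction of the lactone in step 19.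

Step 14
Reactants: 19 diol
Product: 20 C7 tert-butyldimethylsilyl ether (C16 hydroxyl free)
Conditions: t-BuMe2SiCl, imidazole, CH2Cl2, 0 °C
Reagents that add atoms: tert-butyldimethylsilyl chloride, CC(C)(C)[Si](C)(C)Cl
Why: The unhindered primary alcohol is silylated in preference to the secondary alcohol next to the quaternary carbon.

Step 15
Reactants: 20 C7 tert-butyldimethylsilyl ether
Product: 21 C16 ketone (C15 unsubstituted)
Conditions: Dess–Martin periodinane, NaHCO3, CH2Cl2, rt
Reagents that add atoms: none
Why: Mild oxidation of the secondary alcohol; the beta oxygens on C2 and C4 cannot be eliminated because C3 carries no hydrogen.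

Step 16
Reactants: 21 C16 ketone
Product: 22 C15-methyl ketone (methyl trans to C13; same configuration at C15 as the target)
Conditions: LiN(i-Pr)2, THF, −78 °C; then MeI, DMPU, −78 to −40 °C
Reagents that add atoms: iodomethane, CI
Why: Enolate alkylation; C15 is the only enolisable position, and axial attack anti to the axial C14–C13 bond should place the methyl trans to C13. This is the less stable epimer (methyl syn-axial to the silyloxymethyl group on C3), so the step is kept kinetic and no base is used afterwards.

Step 17
Reactants: 22 C15-methyl ketone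
Product: 23 tricyclic diketone (C16 cyclohexanone with quaternary C3; C13 enone)
Conditions: Rh2(cap)4 (cap = caprolactamate, 1 mol %), t-BuOOH (70% aq., 5 equiv), CH2Cl2, rt
Reagents that add atoms: tert-butyl hydroperoxide, CC(C)(C)OO
Why: Dirhodium-catalysed allylic oxidation; the tert-butylperoxyl radical should abstract hydrogen from the secondary C13 next to the unsubstituted alkene carbon rather than from the hindered tertiary C10, and the mixed peroxide collapses to the C13 enone without base.

Step 18
Reactants: 23 tricyclic diketone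
Product: 24 tricyclic oxepanone lactone (C16 carbonyl, ring oxygen on C3; enone intact)
Conditions: CF3CO3H, Na2HPO4, CH2Cl2, 0 °C
Reagents that add atoms: trifluoroperoxyacetic acid, OOC(=O)C(F)(F)F
Why: Baeyer–Villiger oxidation: the peracid adds to the saturated C16 carbonyl to give the Criegee adduct, and the C3–C16 bond anti to the breaking O–O bond migrates to oxygen. The closest known type is the oxidation of alpha-quaternary cyclohexanones to seven-membered lactones with migration of the more substituted carbon. The oxepanone ring is closed by ring expansion (insertion of one oxygen into C3–C16), not by cyclisation, so no end-to-end closure is involved. C3 becomes the oxygen-bearing stereocentre with retention, so its configuration is controlled by the desymmetrisation of step 3. The step needs migration of C3 rather than C15: C3 is fully substituted and migration relieves the syn-axial methyl and silyloxymethyl interaction, although its two beta oxygens lower its aptitude. It also needs chemoselectivity over ring B: the conjugated C13 ketone is less electrophilic and its alkene is electron-poor, so both should react far more slowly. The phosphate buffer takes up trifluoroacetic acid and protects the C15 centre and the silyl ethers.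

Step 19
Reactants: 24 tricyclic oxepanone lactone
Product: 25 lactol allylic alcohol (hemiacetal at C16; hydroxyl at C13)
Conditions: i-Bu2AlH (4 equiv), CH2Cl2, −78 °C
Reagents that add atoms: none
Why: The lactone stops at the lactol at low temperature; the enone is reduced 1,2 at the same time, which is accepted and used to mask C13 until step 27.

Step 20
Reactants: 25 lactol allylic alcohol
Product: 26 bis(triisopropylsilyl) ether (silyl ethers on the C13 and C16 oxygens)
Conditions: i-Pr3SiOSO2CF3 (3 equiv), 2,6-lutidine, CH2Cl2, −78 to 0 °C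
Reagents that add atoms: triisopropylsilyl trifluoromethanesulfonate, CC(C)[Si](OS(=O)(=O)C(F)(F)F)(C(C)C)C(C)C
Why: Silylation of both hydroxyls; the bulky allylic silyl ether resists ionisation in the next step, while the anomeric silyl ether is a good leaving group.

Step 21
Reactants: 26 bis(triisopropylsilyl) ether
Product: 27 tetracyclic oxepane (C16 methylene; silyl ethers on C4, C7 and C13 oxygens)
Conditions: Et3SiH, BF3·OEt2, CH2Cl2, −78 to −40 °C
Reagents that add atoms: none
Why: Ionic reduction of the silyl acetal through the C16 oxocarbenium ion; the ring oxygen stays on C3, so the lactone becomes the cyclic ether.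

Step 22
Reactants: 27 tetracyclic oxepane
Product: 28 primary alcohol at C7
Conditions: pyridinium p-toluenesulfonate, MeOH, rt
Reagents that add atoms: none
Why: Mild acid methanolysis removes the primary tert-butyldimethylsilyl ether and leaves both triisopropylsilyl ethers.

Step 23
Reactants: 28 primary alcohol at C7
Product: 29 C7 aldehyde
Conditions: Dess–Martin periodinane, NaHCO3, CH2Cl2, rt
Reagents that add atoms: none
Why: Buffered oxidation of a primary alcohol; the beta-alkoxy aldehyde is used directly.

Step 24
Reactants: 29 C7 aldehyde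
Product: 30 terminal alkyne (propargyl arm on C9)
Conditions: MeC(O)C(N2)P(O)(OMe)2, K2CO3, MeOH, 0 °C to rt
Reagents that add atoms: dimethyl (1-diazo-2-oxopropyl)phosphonate, CC(=O)C(=[N+]=[N-])P(=O)(OC)OC
Why: Seyferth–Gilbert homologation in its Ohira–Bestmann form adds the carbon that becomes the C7 methyl; the base is mild and a retro-oxa-Michael opening would simply reclose.

Step 25
Reactants: 30 terminal alkyne
Product: 31 2-iodoalkene (C7 carries iodine and a terminal methylene)
Conditions: B-iodo-9-borabicyclo[3.3.1]nonane, pentane/CH2Cl2, −20 °C; then AcOH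
Reagents that add atoms: B-iodo-9-borabicyclo[3.3.1]nonane, IB1C2CCCC1CCC2
Why: Iodoboration puts boron on the terminal carbon and iodine on the internal one, and protonolysis gives the 2-iodo-1-alkene; the trisubstituted ring alkene does not react.

Step 26
Reactants: 31 2-iodoalkene
Product: 32 diol (hydroxyls on C4 and C13)
Conditions: Bu4NF, AcOH, THF, rt to 40 °C
Reagents that add atoms: none
Why: Both triisopropylsilyl ethers are removed together, so no selectivity between them is needed; the fluoride is buffered to spare the alkenyl iodide.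

Step 27
Reactants: 32 diol
Product: 33 keto aldehyde (C4 aldehyde; C13 enone restored)
Conditions: Dess–Martin periodinane (3 equiv), NaHCO3, CH2Cl2, rt
Reagents that add atoms: none
Why: One oxidation turns the neopentyl primary alcohol into the non-enolisable C4 aldehyde and the allylic alcohol back into the enone.

Step 28
Reactants: 33 keto aldehyde
Product: 34 homoallylic alcohol (C4 hydroxyl with the configuration of the target)
Conditions: CH2=CHCH2SnBu3, MgBr2·OEt2, CH2Cl2, −78 °C
Reagents that add atoms: allyltributylstannane, C=CC[Sn](CCCC)(CCCC)CCCC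
Why: Chelation-controlled allylation: magnesium bridges the aldehyde oxygen and the oxepane oxygen on C3, and the allyl group enters from the side of the C3 methyl, away from C2, which gives the required C4 configuration. The hindered conjugated ketone does not react with the stannane.

Step 29
Reactants: 34 homoallylic alcohol
Product: 35 C4 acetate
Conditions: Ac2O, pyridine, 4-(dimethylamino)pyridine (10 mol %), CH2Cl2, rt
Reagents that add atoms: acetic anhydride, CC(=O)OC(C)=O
Why: Acylation protects the C4 hydroxyl through the next three steps; it is removed in step 33 at no extra cost.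

Step 30
Reactants: 35 C4 acetate
Product: 37 C6 aldehyde (C4 acetate; alkenyl iodide; enone), via diol 36 (not isolated)
Conditions: OsO4 (2 mol %), NaIO4, 2,6-lutidine, dioxane/H2O, rt
Reagents that add atoms: sodium periodate, [Na+].[O-]I(=O)(=O)=O
Why: Lemieux–Johnson cleavage; the monosubstituted alkene is dihydroxylated much faster than the conjugated and the iodine-bearing alkenes, both of which are electron-poor.

Step 31
Reactants: 37 C6 aldehyde
Product: 38 tetracyclic allylic alcohol (nine-membered ring closed; (6S) hydroxyl; exocyclic methylene on C7)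
Conditions: CrCl2 (10 equiv), NiCl2 (1 mol %), DMSO/THF, rt, 0.003 M
Reagents that add atoms: none
Why: Nozaki–Hiyama–Kishi reaction: nickel inserts into the C–I bond, the alkenyl group passes to chromium and adds to the aldehyde, forming C6–C7. In 2,9-bridged oxonanes of this kind the closure should go through the conformer with the aldehyde oxygen pointing outwards, which gives the (6S) alcohol.

Step 32
Reactants: 38 tetracyclic allylic alcohol
Product: 39 epoxy alcohol (spiro epoxide at C7, threo to the C6 hydroxyl)
Conditions: VO(acac)2 (5 mol %), t-BuOOH, CH2Cl2, 0 °C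
Reagents that add atoms: tert-butyl hydroperoxide, CC(C)(C)OO
Why: Hydroxyl-directed epoxidation: the vanadium alkoxide of the C6 hydroxyl delivers oxygen to the adjacent exocyclic alkene only. With the extended C5–C8 backbone of the oxonane the hydroxyl lies on the alkene face that leads to the (7R) epoxide.

Step 33
Reactants: 39 epoxy alcohol
Product: 40 tetraol (hydroxyls on C4, C6, C7 and C13; C7 methyl)
Conditions: LiAlH4, THF, 0 °C
Reagents that add atoms: none
Why: Hydride opens the 1,1-disubstituted epoxide at its methylene carbon, giving the tertiary alcohol and the C7 methyl with the C7–O bond untouched; the acetate is cleaved and the enone reduced 1,2 in the same step.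

Step 34
Reactants: 40 tetraol
Product: 41 enone triol (hydroxyls on C4, C6 and C7)
Conditions: MnO2, CH2Cl2, rt
Reagents that add atoms: none
Why: MnO2 oxidises only the allylic C13 alcohol and restores the enone.

Step 35
Reactants: 41 enone triol
Product: 42 target, the 4,6-diacetate
Conditions: Ac2O, pyridine, 4-(dimethylamino)pyridine (10 mol %), CH2Cl2, rt
Reagents that add atoms: acetic anhydride, CC(=O)OC(C)=O
Why: Acylation of the two secondary alcohols; the tertiary C7 alcohol should not react under these conditions.

## Compound list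

1 | 2-methylcyclohexane-1,3-dione | CC1C(=O)CCCC1=O | starting material
2 | formaldehyde | C=O | starting material
3 | 2-(hydroxymethyl)-2-methylcyclohexane-1,3-dione | CC1(CO)C(=O)CCCC1=O | intermediate
4 | 2-methyl-2-{[(triisopropylsilyl)oxy]methyl}cyclohexane-1,3-dione | CC1(CO[Si](C(C)C)(C(C)C)C(C)C)C(=O)CCCC1=O | intermediate
5 | (2S,3S)-3-hydroxy-2-methyl-2-{[(triisopropylsilyl)oxy]methyl}cyclohexan-1-one | O=C1CCC[C@H](O)[C@]1(C)CO[Si](C(C)C)(C(C)C)C(C)C | intermediate
6 | (2S,3S)-3-(benzyloxy)-2-methyl-2-{[(triisopropylsilyl)oxy]methyl}cyclohexan-1-one | O=C1CCC[C@H](OCc2ccccc2)[C@]1(C)CO[Si](C(C)C)(C(C)C)C(C)C | intermediate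
7 | trimethylsilyl enol ether of 6 | C[Si](C)(C)OC1=CCC[C@H](OCc2ccccc2)[C@]1(C)CO[Si](C(C)C)(C(C)C)C(C)C | intermediate (not isolated)
8 | (5S,6S)-5-(benzyloxy)-6-methyl-6-{[(triisopropylsilyl)oxy]methyl}cyclohex-2-en-1-one | O=C1C=CC[C@H](OCc2ccccc2)[C@]1(C)CO[Si](C(C)C)(C(C)C)C(C)C | intermediate
9 | 2-(benzyloxy)acetaldehyde | O=CCOCc1ccccc1 | starting material
10 | 3-(triphenylphosphoranylidene)butan-2-one | CC(=O)C(C)=P(c1ccccc1)(c1ccccc1)c1ccccc1 | starting material
11 | (E)-5-(benzyloxy)-3-methylpent-3-en-2-one | CC(=O)/C(C)=C/COCc1ccccc1 | intermediate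
12 | diethyl (E)-5-(benzyloxy)-3-methylpenta-1,3-dien-2-yl phosphate | C=C(OP(=O)(OCC)OCC)/C(C)=C/COCc1ccccc1 | intermediate
13 | cis-octalone Diels–Alder adduct (C2 ketone, C12 enol phosphate, two benzyl ethers) | O=C1[C@@H]2[C@@H](CC(OP(=O)(OCC)OCC)=C(C)[C@@H]2COCc2ccccc2)C[C@H](OCc2ccccc2)[C@]1(C)CO[Si](C(C)C)(C(C)C)C(C)C | intermediate
14 | triol (C2, C9, C16 hydroxyls; C11=C12 alkene) | O[C@@H]1[C@@H]2[C@@H](CC=C(C)[C@@H]2CO)C[C@H](O)[C@]1(C)CO[Si](C(C)C)(C(C)C)C(C)C | intermediate
15 | γ-lactone (C9 carbonyl, C2 oxygen) | O=C1O[C@@H]2[C@@H]3[C@@H](CC=C(C)[C@@H]31)C[C@H](O)[C@]2(C)CO[Si](C(C)C)(C(C)C)C(C)C | intermediate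
16 | lactol (C9 hemiacetal, anomer mixture) | OC1O[C@@H]2[C@@H]3[C@@H](CC=C(C)[C@@H]31)C[C@H](O)[C@]2(C)CO[Si](C(C)C)(C(C)C)C(C)C | intermediate
17 | hydroxy enoate (E enoate on C10, free C2 hydroxyl) | COC(=O)/C=C/[C@H]1C(C)=CC[C@H]2C[C@H](O)[C@](C)(CO[Si](C(C)C)(C(C)C)C(C)C)[C@H](O)[C@@H]12 | intermediate (not isolated)
18 | tetrahydrofuran ester | COC(=O)C[C@H]2O[C@@H]3[C@@H]4[C@@H](CC=C(C)[C@@H]42)C[C@H](O)[C@]3(C)CO[Si](C(C)C)(C(C)C)C(C)C | intermediate
19 | diol (C7 and C16 hydroxyls) | OCC[C@H]2O[C@@H]3[C@@H]4[C@@H](CC=C(C)[C@@H]42)C[C@H](O)[C@]3(C)CO[Si](C(C)C)(C(C)C)C(C)C | intermediate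
20 | C7 tert-butyldimethylsilyl ether, C16 alcohol | CC(C)(C)[Si](C)(C)OCC[C@H]2O[C@@H]3[C@@H]4[C@@H](CC=C(C)[C@@H]42)C[C@H](O)[C@]3(C)CO[Si](C(C)C)(C(C)C)C(C)C | intermediate
21 | C16 ketone | CC(C)(C)[Si](C)(C)OCC[C@H]2O[C@@H]3[C@@H]4[C@@H](CC=C(C)[C@@H]42)CC(=O)[C@]3(C)CO[Si](C(C)C)(C(C)C)C(C)C | intermediate
22 | C15-methyl ketone | CC(C)(C)[Si](C)(C)OCC[C@H]2O[C@@H]3[C@@H]4[C@@H](CC=C(C)[C@@H]42)[C@H](C)C(=O)[C@]3(C)CO[Si](C(C)C)(C(C)C)C(C)C | intermediate
23 | tricyclic diketone (C16 cyclohexanone, C13 enone), substrate of the key step | CC(C)(C)[Si](C)(C)OCC[C@H]2O[C@@H]3[C@@H]4[C@@H](C(=O)C=C(C)[C@@H]42)[C@H](C)C(=O)[C@]3(C)CO[Si](C(C)C)(C(C)C)C(C)C | intermediate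
24 | tricyclic oxepanone lactone, product of the key step | CC(C)(C)[Si](C)(C)OCC[C@H]2O[C@@H]3[C@@H]4[C@@H](C(=O)C=C(C)[C@@H]42)[C@H](C)C(=O)O[C@]3(C)CO[Si](C(C)C)(C(C)C)C(C)C | intermediate
25 | lactol allylic alcohol | CC(C)(C)[Si](C)(C)OCC[C@H]2O[C@@H]3[C@@H]4[C@@H](C(O)C=C(C)[C@@H]42)[C@H](C)C(O)O[C@]3(C)CO[Si](C(C)C)(C(C)C)C(C)C | intermediate
26 | bis(triisopropylsilyl) ether at the C13 and C16 oxygens | CC(C)(C)[Si](C)(C)OCC[C@H]2O[C@@H]3[C@@H]4[C@@H](C(O[Si](C(C)C)(C(C)C)C(C)C)C=C(C)[C@@H]42)[C@H](C)C(O[Si](C(C)C)(C(C)C)C(C)C)O[C@]3(C)CO[Si](C(C)C)(C(C)C)C(C)C | intermediate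
27 | tetracyclic oxepane | CC(C)(C)[Si](C)(C)OCC[C@H]2O[C@@H]3[C@@H]4[C@@H](C(O[Si](C(C)C)(C(C)C)C(C)C)C=C(C)[C@@H]42)[C@H](C)CO[C@]3(C)CO[Si](C(C)C)(C(C)C)C(C)C | intermediate
28 | primary alcohol at C7 | OCC[C@H]2O[C@@H]3[C@@H]4[C@@H](C(O[Si](C(C)C)(C(C)C)C(C)C)C=C(C)[C@@H]42)[C@H](C)CO[C@]3(C)CO[Si](C(C)C)(C(C)C)C(C)C | intermediate
29 | C7 aldehyde | O=CC[C@H]2O[C@@H]3[C@@H]4[C@@H](C(O[Si](C(C)C)(C(C)C)C(C)C)C=C(C)[C@@H]42)[C@H](C)CO[C@]3(C)CO[Si](C(C)C)(C(C)C)C(C)C | intermediate
30 | terminal alkyne | C#CC[C@H]2O[C@@H]3[C@@H]4[C@@H](C(O[Si](C(C)C)(C(C)C)C(C)C)C=C(C)[C@@H]42)[C@H](C)CO[C@]3(C)CO[Si](C(C)C)(C(C)C)C(C)C | intermediate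
31 | 2-iodoalkene | C=C(I)C[C@H]2O[C@@H]3[C@@H]4[C@@H](C(O[Si](C(C)C)(C(C)C)C(C)C)C=C(C)[C@@H]42)[C@H](C)CO[C@]3(C)CO[Si](C(C)C)(C(C)C)C(C)C | intermediate
32 | diol (C4 and C13 hydroxyls) | C=C(I)C[C@H]2O[C@@H]3[C@@H]4[C@@H](C(O)C=C(C)[C@@H]42)[C@H](C)CO[C@]3(C)CO | intermediate
33 | keto aldehyde (C4 aldehyde, C13 enone) | C=C(I)C[C@H]2O[C@@H]3[C@@H]4[C@@H](C(=O)C=C(C)[C@@H]42)[C@H](C)CO[C@]3(C)C=O | intermediate
34 | homoallylic alcohol at C4 | C=C(I)C[C@H]2O[C@@H]3[C@@H]4[C@@H](C(=O)C=C(C)[C@@H]42)[C@H](C)CO[C@]3(C)[C@@H](O)CC=C | intermediate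
35 | C4 acetate | C=C(I)C[C@H]2O[C@@H]3[C@@H]4[C@@H](C(=O)C=C(C)[C@@H]42)[C@H](C)CO[C@]3(C)[C@@H](OC(C)=O)CC=C | intermediate
36 | diol from the terminal alkene | C=C(I)C[C@H]2O[C@@H]3[C@@H]4[C@@H](C(=O)C=C(C)[C@@H]42)[C@H](C)CO[C@]3(C)[C@@H](OC(C)=O)CC(O)CO | intermediate (not isolated)
37 | C6 aldehyde | C=C(I)C[C@H]2O[C@@H]3[C@@H]4[C@@H](C(=O)C=C(C)[C@@H]42)[C@H](C)CO[C@]3(C)[C@@H](OC(C)=O)CC=O | intermediate
38 | tetracyclic allylic alcohol (C6 hydroxyl, C7 methylene, C4 acetate) | CC(=O)O[C@H]1C[C@H](O)C(=C)C[C@H]2O[C@@H]3[C@@H]4[C@@H](C(=O)C=C(C)[C@@H]42)[C@H](C)CO[C@]13C | intermediate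
39 | epoxy alcohol | CC(=O)O[C@H]1C[C@H](O)[C@@]5(OC5)C[C@H]2O[C@@H]3[C@@H]4[C@@H](C(=O)C=C(C)[C@@H]42)[C@H](C)CO[C@]13C | intermediate
40 | tetraol | O[C@H]1C[C@H](O)[C@@](C)(O)C[C@H]2O[C@@H]3[C@@H]4[C@@H](C(O)C=C(C)[C@@H]42)[C@H](C)CO[C@]13C | intermediate
41 | enone triol | O[C@H]1C[C@H](O)[C@@](C)(O)C[C@H]2O[C@@H]3[C@@H]4[C@@H](C(=O)C=C(C)[C@@H]42)[C@H](C)CO[C@]13C | intermediate
42 | CNP0212231.3, the 4,6-diacetate | CC(=O)O[C@H]1C[C@H](OC(C)=O)[C@@](C)(O)C[C@H]2O[C@@H]3[C@@H]4[C@@H](C(=O)C=C(C)[C@@H]42)[C@H](C)CO[C@]13C | target

## Step count and least certain steps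

Total step count: 35. Longest linear sequence: 33 (steps 1–5 and 8–35); the diene branch is 2 steps (6 and 7).

**Step 18 (key step).** The most likely failure is competing migration of the secondary C15, because the two beta oxygens on C3 lower its migratory aptitude; acid-promoted epimerisation at C15 is the second concern. Fallback: move the oxidation to the ketone without the C15 methyl, where C3 competes only with a methylene.
- It sets out from 21. Allylic oxidation as in step 17 gives enone ketone F1, and the peracid gives lactone F2.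
- NaBH4 with CeCl3 gives allylic alcohol F3, and i-Pr3SiOSO2CF3 gives silyl ether F4.
- Methylation of the lactone enolate (LiN(i-Pr)2, MeI), anti to C13, gives methyl lactone F5.
- i-Bu2AlH gives lactol F6, and Et3SiH with BF3·OEt2 brings the route back at 27.

**Step 8.** The phosphate may tie up the Lewis acid, so that cycloaddition is slow and the diene decomposes. Fallback: drop the oxygen substituent on the diene. From 11, methylenation with Ph3P=CH2 gives (E)-5-(benzyloxy)-3-methylpenta-1,3-diene F7. Its AlCl3-promoted cycloaddition with 8 gives octalone F8, which already has the C11=C12 alkene, and Li in NH3 returns the route at 14. The price is that regiochemistry then rests on the 1-alkyl (ortho) preference alone.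

**Step 16.** Facial selectivity may be poor or a second alkylation may occur, because the required methyl is axial and syn to the C3 substituent.

**Step 17.** Site selectivity may be poor (abstraction at C10–H or next to the ether oxygens), or C15 may epimerise. Fallback: an ionic transposition before the ketone exists.
- From 20, m-chloroperbenzoic acid gives epoxide F9.
- Phenylselenide (PhSeSePh, NaBH4) opens it at C12 to hydroxy selenide F10.
- H2O2 gives tertiary allylic alcohol F11 by selenoxide elimination towards C13.
- Pyridinium chlorochromate effects oxidative transposition and oxidises the C16 alcohol, giving enone ketone F1.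
- F1 is carried through F2–F6 as described for step 18 and returns at 27.

**Step 31.** Facial selectivity in the addition to the aldehyde may be poor (C6 epimer), alongside oligomerisation at the dilution used. Fallback for the stereocentre: from 37, the crude cyclisation product is oxidised with Dess–Martin periodinane to cross-conjugated enone F12. F12 is reduced at the less hindered C6 carbonyl under reagent control (CBS reduction), returning at 38.

**Step 32.** Oxygen may be delivered to the wrong face, since acyclic models for allylic alcohols with a geminal substituent favour the erythro product. Fallback: osmylation, which attacks anti to the allylic oxygen and so has the opposite facial sense.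
- From 38, OsO4 with N-methylmorpholine N-oxide gives triol F13.
- p-Toluenesulfonyl chloride in pyridine gives primary sulfonate F14.
- LiAlH4 displaces the sulfonate, cleaves the acetate and reduces the enone, returning at 40.

## Further compounds

F1 | step 18 | enone ketone without the C15 methyl | CC(C)(C)[Si](C)(C)OCC[C@H]2O[C@@H]3[C@@H]4[C@@H](C(=O)C=C(C)[C@@H]42)CC(=O)[C@]3(C)CO[Si](C(C)C)(C(C)C)C(C)C
F2 | step 18 | lactone without the C15 methyl | CC(C)(C)[Si](C)(C)OCC[C@H]2O[C@@H]3[C@@H]4[C@@H](C(=O)C=C(C)[C@@H]42)CC(=O)O[C@]3(C)CO[Si](C(C)C)(C(C)C)C(C)C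
F3 | step 18 | allylic alcohol lactone | CC(C)(C)[Si](C)(C)OCC[C@H]2O[C@@H]3[C@@H]4[C@@H](C(O)C=C(C)[C@@H]42)CC(=O)O[C@]3(C)CO[Si](C(C)C)(C(C)C)C(C)C
F4 | step 18 | C13 triisopropylsilyl ether lactone | CC(C)(C)[Si](C)(C)OCC[C@H]2O[C@@H]3[C@@H]4[C@@H](C(O[Si](C(C)C)(C(C)C)C(C)C)C=C(C)[C@@H]42)CC(=O)O[C@]3(C)CO[Si](C(C)C)(C(C)C)C(C)C
F5 | step 18 | C15-methyl lactone | CC(C)(C)[Si](C)(C)OCC[C@H]2O[C@@H]3[C@@H]4[C@@H](C(O[Si](C(C)C)(C(C)C)C(C)C)C=C(C)[C@@H]42)[C@H](C)C(=O)O[C@]3(C)CO[Si](C(C)C)(C(C)C)C(C)C
F6 | step 18 | lactol with C13 silyl ether | CC(C)(C)[Si](C)(C)OCC[C@H]2O[C@@H]3[C@@H]4[C@@H](C(O[Si](C(C)C)(C(C)C)C(C)C)C=C(C)[C@@H]42)[C@H](C)C(O)O[C@]3(C)CO[Si](C(C)C)(C(C)C)C(C)C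
F7 | step 8 | (E)-5-(benzyloxy)-3-methylpenta-1,3-diene | C=C/C(C)=C/COCc1ccccc1
F8 | step 8 | octalone with C11=C12 alkene | O=C1[C@@H]2[C@@H](CC=C(C)[C@@H]2COCc2ccccc2)C[C@H](OCc2ccccc2)[C@]1(C)CO[Si](C(C)C)(C(C)C)C(C)C
F9 | step 17 | C11–C12 epoxide | CC(C)(C)[Si](C)(C)OCC[C@H]2O[C@@H]3[C@@H]4[C@@H](CC5OC5(C)[C@@H]42)C[C@H](O)[C@]3(C)CO[Si](C(C)C)(C(C)C)C(C)C
F10 | step 17 | hydroxy selenide | CC(C)(C)[Si](C)(C)OCC[C@H]2O[C@@H]3[C@@H]4[C@@H](CC([Se]c5ccccc5)C(C)(O)[C@@H]42)C[C@H](O)[C@]3(C)CO[Si](C(C)C)(C(C)C)C(C)C
F11 | step 17 | tertiary allylic alcohol | CC(C)(C)[Si](C)(C)OCC[C@H]2O[C@@H]3[C@@H]4[C@@H](C=CC(C)(O)[C@@H]42)C[C@H](O)[C@]3(C)CO[Si](C(C)C)(C(C)C)C(C)C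
F12 | step 31 | C6 enone | CC(=O)O[C@H]1CC(=O)C(=C)C[C@H]2O[C@@H]3[C@@H]4[C@@H](C(=O)C=C(C)[C@@H]42)[C@H](C)CO[C@]13C
F13 | step 32 | triol with hydroxymethyl on C7 | CC(=O)O[C@H]1C[C@H](O)[C@@](CO)(O)C[C@H]2O[C@@H]3[C@@H]4[C@@H](C(=O)C=C(C)[C@@H]42)[C@H](C)CO[C@]13C
F14 | step 32 | primary p-toluenesulfonate | CC(=O)O[C@H]1C[C@H](O)[C@@](COS(=O)(=O)c5ccc(C)cc5)(O)C[C@H]2O[C@@H]3[C@@H]4[C@@H](C(=O)C=C(C)[C@@H]42)[C@H](C)CO[C@]13C
A1 | alternative 1 | cis-fused bicyclic lactone silyl enol ether | O=C1O[C@@H]([C@](C)(OCc2ccc(OC)cc2)CO[Si](C)(C)C(C)(C)C)[C@@H]2[C@H]([C@H](C)COCc3ccccc3)C(O[Si](C)(C)C(C)(C)C)=C[C@H](C)[C@H]12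
A2 | alternative 2 | fully protected tetracycle | CC(C)(C)[Si](C)(C)O[C@H]1C[C@H](O[Si](C)(C)C(C)(C)C)[C@@](C)(O[Si](CC)(CC)CC)C[C@H]2O[C@@H]3[C@@H]4[C@@H](C5(OCCO5)C=C(C)[C@@H]42)[C@H](C)CO[C@]13C
A3 | alternative 3 | bridged oxonene ketone | CC(C)(C)[Si](C)(C)O[C@H]1C/C=C(C)\C[C@H]2O[C@H](CC2=O)[C@]1(C)O[Si](CC)(CC)CC
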